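The flavone is cut between C2 of the 4H-chromen-4-one ring and C1′ of the B ring. The key step exploits the acidity of the C2–H of the pyranone ring (an sp2 C–H next to O1 and conjugated with the C4 carbonyl): a Lewis-acid-free TMP-zinc base zincates a 5,7-bis(MOM)-8-prenylchromone at C2, and the organozinc is cross-coupled in the same flask (Negishi) with unprotected 5-bromo-2-methoxy-3-prenylphenol. The chromone needs no leaving group at C2 and the B-ring phenol no protecting group. The bromophenol comes from 2,4,6-tribromoanisole by two ortho-selective Br/Mg exchanges, the chromone from phloroacetophenone. Acidic MOM removal ends the route.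

Key step: step 6

Remark: the target has no stereocentre, and both alkenes carry two identical methyl groups, so it is achiral and no stereocontrol is required.

Step 1
Reactants: 1 1-(2,4,6-trihydroxyphenyl)ethanone (phloroacetophenone)
Product: 2 1-[2,4,6-trihydroxy-3-(3-methylbut-2-en-1-yl)phenyl]ethanone
Conditions: prenyl bromide (0.9 equiv), DBU, THF, 0 °C → rt
Reagents that add atoms: prenyl bromide (1-bromo-3-methylbut-2-ene), CC(C)=CCBr
Why: Nuclear C-alkylation of the ambident phloroglucinol-type phenoxide with an allylic bromide; the two free ring positions are equivalent, so a single mono-C-prenyl product is possible, and a deficit of bromide limits double alkylation.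

Step 2
Reactants: 2 1-[2,4,6-trihydroxy-3-(3-methylbut-2-en-1-yl)phenyl]ethanone
Product: 3 1-[2-hydroxy-4,6-bis(methoxymethoxy)-3-(3-methylbut-2-en-1-yl)phenyl]ethanone
Conditions: MOMCl (2.1 equiv), i-Pr2NEt, CH2Cl2, 0 °C → rt
Reagents that add atoms: chloromethyl methyl ether (MOMCl), COCCl
Why: O-alkylation (MOM acetal formation) should take the 4-OH and the less hindered 6-OH, while the 2-OH, flanked by prenyl and acetyl and held in the hydrogen bond to the carbonyl, stays free; this fixes the later ring closure on the oxygen next to the prenyl group.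

Step 3
Reactants: 3 1-[2-hydroxy-4,6-bis(methoxymethoxy)-3-(3-methylbut-2-en-1-yl)phenyl]ethanone
Product: 5 5,7-bis(methoxymethoxy)-8-(3-methylbut-2-en-1-yl)-4H-chromen-4-one, via enaminone 4 (not isolated)
Conditions: DMF-DMA, toluene, 95 °C; then AcOH, CH2Cl2, 40 °C
Reagents that add atoms: N,N-dimethylformamide dimethyl acetal (DMF-DMA), COC(OC)N(C)C
Why: Condensation of the methyl ketone with the amide acetal gives the o-hydroxyaryl enaminone, and acid-mediated addition of the free 2-OH with loss of dimethylamine closes the pyranone (enaminone chromone synthesis); acetic acid is too weak to cleave the aryl MOM ethers.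

Step 4
Reactants: 6 2,4,6-tribromoanisole
Product: 8 1,5-dibromo-2-methoxy-3-(3-methylbut-2-en-1-yl)benzene, via aryl Grignard 7 (not isolated)
Conditions: i-PrMgCl·LiCl (1.05 equiv), THF, −20 °C; then CuI (5 mol %), prenyl bromide, −20 °C → rt
Reagents that add atoms: prenyl bromide (1-bromo-3-methylbut-2-ene), CC(C)=CCBr
Why: Br/Mg exchange should occur at one of the two equivalent bromines ortho to the coordinating, inductively stabilising methoxy group; copper-catalysed allylic substitution at the primary carbon of prenyl bromide (the tertiary γ-carbon is hindered) then gives the linear prenyl arene.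

Step 5
Reactants: 8 1,5-dibromo-2-methoxy-3-(3-methylbut-2-en-1-yl)benzene
Product: 11 5-bromo-2-methoxy-3-(3-methylbut-2-en-1-yl)phenol, via aryl Grignard 9 (not isolated), via dimethyl arylboronate 10 (not isolated)
Conditions: i-PrMgCl·LiCl (1.1 equiv), THF, 0 °C → rt; B(OMe)3, −15 °C → rt; then 30% aq. H2O2, 0 °C → rt
Reagents that add atoms: hydrogen peroxide, OO
Why: A second methoxy-directed Br/Mg exchange should take the ortho bromine and leave the para bromine; borylation and oxidative 1,2-aryl migration (boronate oxidation, made basic by the magnesium methoxide in the pot) give the phenol, and aqueous H2O2 does not attack the unactivated trisubstituted alkene or the aryl bromide.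

Step 6
Reactants: 5 5,7-bis(methoxymethoxy)-8-(3-methylbut-2-en-1-yl)-4H-chromen-4-one; 11 5-bromo-2-methoxy-3-(3-methylbut-2-en-1-yl)phenol
Product: 13 2-[3-hydroxy-4-methoxy-5-(3-methylbut-2-en-1-yl)phenyl]-5,7-bis(methoxymethoxy)-8-(3-methylbut-2-en-1-yl)-4H-chromen-4-one, via 2-chromonylzinc chloride 12 (not isolated)
Conditions: 5 (1.5 equiv), TMPZnCl·LiCl (1.6 equiv), THF, 25 °C; then slow addition to 11, Pd(OAc)2 (2 mol %), SPhos (4 mol %), THF, 25 → 40 °C
Reagents that add atoms: none
Why: TMPZnCl·LiCl should remove the most acidic proton of 5, the C2–H of the pyranone ring (sp2 C–H alpha to O1 and beta to the C4 carbonyl), to give the alkenylzinc 12; Pd(0)/SPhos inserts into the C–Br bond of 11, and transmetalation and reductive elimination form the C2–C1′ bond. The closest known reaction type is the TMP-zinc-base C2-zincation of chromones followed by Negishi cross-coupling to flavones, together with Negishi couplings of aryl bromides that carry a free OH. No ring is closed and no stereocentre is formed. The step needs zincation at C2 rather than C3, which a magnesium-free, Lewis-acid-free base should secure (carbonyl-bound Lewis acids steer metalation to C3); the C6–H between the two MOM ethers and the benzylic/allylic CH2 groups are far too weakly acidic for a zinc amide. It also needs the coupling to outrun protonolysis of the C–Zn bond by the phenol of 11; slow addition of 12 to the catalyst/11 mixture and the excess of 12 serve this, and any protonolysis only returns 5.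

Step 7
Reactants: 13 2-[3-hydroxy-4-methoxy-5-(3-methylbut-2-en-1-yl)phenyl]-5,7-bis(methoxymethoxy)-8-(3-methylbut-2-en-1-yl)-4H-chromen-4-one
Product: 14 5,7-dihydroxy-2-[3-hydroxy-4-methoxy-5-(3-methylbut-2-en-1-yl)phenyl]-8-(3-methylbut-2-en-1-yl)-4H-chromen-4-one (target)
Conditions: 3 M aq. HCl, MeOH, 50 °C, short reaction time
Reagents that add atoms: none
Why: Acid-catalysed acetal cleavage (transacetalisation to dimethoxymethane) frees the 5- and 7-OH; dilute acid, moderate temperature and a short time are chosen so that the 7-OH/8-prenyl pair should not cyclise to a chroman, and the methyl ether and both alkenes are inert.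

Compound list
1 | 1-(2,4,6-trihydroxyphenyl)ethanone (phloroacetophenone) | CC(=O)c1c(O)cc(O)cc1O | starting material
2 | 1-[2,4,6-trihydroxy-3-(3-methylbut-2-en-1-yl)phenyl]ethanone | CC(=O)c1c(O)cc(O)c(CC=C(C)C)c1O | intermediate
3 | 1-[2-hydroxy-4,6-bis(methoxymethoxy)-3-(3-methylbut-2-en-1-yl)phenyl]ethanone | CC(=O)c1c(OCOC)cc(OCOC)c(CC=C(C)C)c1O | intermediate
4 | (E)-3-(dimethylamino)-1-[2-hydroxy-4,6-bis(methoxymethoxy)-3-(3-methylbut-2-en-1-yl)phenyl]prop-2-en-1-one (enaminone, not isolated) | CN(C)/C=C/C(=O)c1c(OCOC)cc(OCOC)c(CC=C(C)C)c1O | intermediate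
5 | 5,7-bis(methoxymethoxy)-8-(3-methylbut-2-en-1-yl)-4H-chromen-4-one | O=c1ccoc2c(CC=C(C)C)c(OCOC)cc(OCOC)c12 | intermediate
6 | 2,4,6-tribromoanisole (1,3,5-tribromo-2-methoxybenzene) | COc1c(Br)cc(Br)cc1Br | starting material
7 | (3,5-dibromo-2-methoxyphenyl)magnesium chloride (aryl Grignard, not isolated) | COc1c(Br)cc(Br)cc1[Mg]Cl | intermediate
8 | 1,5-dibromo-2-methoxy-3-(3-methylbut-2-en-1-yl)benzene | COc1c(Br)cc(Br)cc1CC=C(C)C | intermediate
9 | [5-bromo-2-methoxy-3-(3-methylbut-2-en-1-yl)phenyl]magnesium chloride (aryl Grignard, not isolated) | COc1c([Mg]Cl)cc(Br)cc1CC=C(C)C | intermediate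
10 | dimethyl [5-bromo-2-methoxy-3-(3-methylbut-2-en-1-yl)phenyl]boronate (not isolated) | COB(OC)c1cc(Br)cc(CC=C(C)C)c1OC | intermediate
11 | 5-bromo-2-methoxy-3-(3-methylbut-2-en-1-yl)phenol | COc1c(O)cc(Br)cc1CC=C(C)C | intermediate
12 | chloro[5,7-bis(methoxymethoxy)-8-(3-methylbut-2-en-1-yl)-4-oxo-4H-chromen-2-yl]zinc (2-chromonylzinc chloride, not isolated) | O=c1cc([Zn]Cl)oc2c(CC=C(C)C)c(OCOC)cc(OCOC)c12 | intermediate
13 | 2-[3-hydroxy-4-methoxy-5-(3-methylbut-2-en-1-yl)phenyl]-5,7-bis(methoxymethoxy)-8-(3-methylbut-2-en-1-yl)-4H-chromen-4-one | COc1c(O)cc(-c2cc(=O)c3c(OCOC)cc(OCOC)c(CC=C(C)C)c3o2)cc1CC=C(C)C | intermediate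
14 | 5,7-dihydroxy-2-[3-hydroxy-4-methoxy-5-(3-methylbut-2-en-1-yl)phenyl]-8-(3-methylbut-2-en-1-yl)-4H-chromen-4-one | COc1c(O)cc(-c2cc(=O)c3c(O)cc(O)c(CC=C(C)C)c3o2)cc1CC=C(C)C | target

Total step count: 7. Longest linear sequence: 5 steps (steps 1, 2, 3, 6, 7).

Steps most likely to fail

Step 6. Metalation could occur at C3, or the amide could add to and open the pyranone, instead of clean C2 zincation; the phenolic OH of 11 could also protonate the C–Zn bond before transmetalation. The fallback forms the same C2–C1′ bond from boron instead of zinc and sets out from 11 and 5. Miyaura borylation of 11 (B2pin2, PdCl2(dppf), KOAc, dioxane, 80 °C) should give 2-methoxy-3-(3-methylbut-2-en-1-yl)-5-(4,4,5,5-tetramethyl-1,3,2-dioxaborolan-2-yl)phenol F1. Rh(I)-catalysed conjugate addition of F1 to 5 ([Rh(cod)Cl]2, KOH, dioxane/H2O, 60 °C), which tolerates the free OH, should give the racemic flavanone 2-[3-hydroxy-4-methoxy-5-(3-methylbut-2-en-1-yl)phenyl]-5,7-bis(methoxymethoxy)-8-(3-methylbut-2-en-1-yl)chroman-4-one F2. Aerobic dehydrogenation (Pd(TFA)2/DMSO, O2, 80 °C) erases the C2 stereocentre and comes back to the route at 13.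

Step 5. The exchange could take the para bromine or both bromines instead of only the ortho one, and the Grignard reagent could be protonated before borylation. The fallback avoids the second exchange; it sets out from 8 and from 12 (made from 5 as in step 6). Site-selective Negishi coupling at the unhindered bromine para to the methoxy group (the other is shielded by OMe; Pd(OAc)2/SPhos, THF, 25 °C) should give 2-[3-bromo-4-methoxy-5-(3-methylbut-2-en-1-yl)phenyl]-5,7-bis(methoxymethoxy)-8-(3-methylbut-2-en-1-yl)-4H-chromen-4-one F3. Miyaura borylation of the remaining C–Br bond (B2pin2, PdCl2(dppf), KOAc, dioxane, 90 °C) should give the boronate 2-[4-methoxy-3-(3-methylbut-2-en-1-yl)-5-(4,4,5,5-tetramethyl-1,3,2-dioxaborolan-2-yl)phenyl]-5,7-bis(methoxymethoxy)-8-(3-methylbut-2-en-1-yl)-4H-chromen-4-one F4. Oxidation (NaBO3·4H2O, THF/H2O, rt) comes back to the route at 13.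

Step 2. Protection could fall on the 2-OH instead of the 6-OH, or on all three hydroxyls, which would later lead to the 6-prenyl chromone. The fallback sets the prenyl position by a rearrangement instead of by selective protection; it sets out from 1 and also bypasses step 1.
- Mono-protection of the non-chelated 4-OH (MOMCl 1 equiv, K2CO3, acetone) should give 1-[2,6-dihydroxy-4-(methoxymethoxy)phenyl]ethanone F5.
- DMF-DMA should give the enaminone (E)-3-(dimethylamino)-1-[2,6-dihydroxy-4-(methoxymethoxy)phenyl]prop-2-en-1-one F6, which AcOH cyclises through either of its equivalent ortho hydroxyls to 5-hydroxy-7-(methoxymethoxy)-4H-chromen-4-one F7.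
- O-Prenylation (prenyl bromide, K2CO3, acetone, reflux) should give 7-(methoxymethoxy)-5-[(3-methylbut-2-en-1-yl)oxy]-4H-chromen-4-one F8.
- Eu(fod)3-catalysed para-Claisen–Cope rearrangement (CHCl3, 60 °C; C6 then C8) should give 5-hydroxy-7-(methoxymethoxy)-8-(3-methylbut-2-en-1-yl)-4H-chromen-4-one F9.
- MOM protection of the 5-OH (MOMCl, NaH, DMF) comes back to the route at 5.

Further compounds
F1 | step 6 | 2-methoxy-3-(3-methylbut-2-en-1-yl)-5-(4,4,5,5-tetramethyl-1,3,2-dioxaborolan-2-yl)phenol | COc1c(O)cc(B2OC(C)(C)C(C)(C)O2)cc1CC=C(C)C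
F2 | step 6 | 2-[3-hydroxy-4-methoxy-5-(3-methylbut-2-en-1-yl)phenyl]-5,7-bis(methoxymethoxy)-8-(3-methylbut-2-en-1-yl)chroman-4-one (racemic) | COc1c(O)cc(C2CC(=O)c3c(OCOC)cc(OCOC)c(CC=C(C)C)c3O2)cc1CC=C(C)C
F3 | step 5 | 2-[3-bromo-4-methoxy-5-(3-methylbut-2-en-1-yl)phenyl]-5,7-bis(methoxymethoxy)-8-(3-methylbut-2-en-1-yl)-4H-chromen-4-one | COc1c(Br)cc(-c2cc(=O)c3c(OCOC)cc(OCOC)c(CC=C(C)C)c3o2)cc1CC=C(C)C
F4 | step 5 | 2-[4-methoxy-3-(3-methylbut-2-en-1-yl)-5-(4,4,5,5-tetramethyl-1,3,2-dioxaborolan-2-yl)phenyl]-5,7-bis(methoxymethoxy)-8-(3-methylbut-2-en-1-yl)-4H-chromen-4-one | COc1c(B2OC(C)(C)C(C)(C)O2)cc(-c2cc(=O)c3c(OCOC)cc(OCOC)c(CC=C(C)C)c3o2)cc1CC=C(C)C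
F5 | step 2 | 1-[2,6-dihydroxy-4-(methoxymethoxy)phenyl]ethanone | CC(=O)c1c(O)cc(OCOC)cc1O
F6 | step 2 | (E)-3-(dimethylamino)-1-[2,6-dihydroxy-4-(methoxymethoxy)phenyl]prop-2-en-1-one | CN(C)/C=C/C(=O)c1c(O)cc(OCOC)cc1O
F7 | step 2 | 5-hydroxy-7-(methoxymethoxy)-4H-chromen-4-one | O=c1ccoc2cc(OCOC)cc(O)c12
F8 | step 2 | 7-(methoxymethoxy)-5-[(3-methylbut-2-en-1-yl)oxy]-4H-chromen-4-one | O=c1ccoc2cc(OCOC)cc(OCC=C(C)C)c12
F9 | step 2 | 5-hydroxy-7-(methoxymethoxy)-8-(3-methylbut-2-en-1-yl)-4H-chromen-4-one | O=c1ccoc2c(CC=C(C)C)c(OCOC)cc(O)c12
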